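Readings and results are simulated from invented constants; scatter was added.

No rate constant of this flask is given, so every estimate has to be read from the runs, in which starting material and coupling partner join to target on a catalyst.

| flask | starting material | coupling partner | free catalyst | target | time |
|---|---|---|---|---|---|
| eta | 0.400 M | 1.00 M | 0.0120 M |  |  |
| theta | 0.800 M | 1.00 M | 0.0120 M |  |  |
| gamma | 0.400 M | 1.00 M | 0.0120 M | 0.200 M |  |
| epsilon | 0.400 M | 0.500 M | 0.0120 M |  |  |
| beta | 1.20 M | 2.00 M | 0.0120 M |  | 19 min |

| eta run: time / min | eta run: [target] / M | theta run: time / min | theta run: [target] / M | gamma run: time / min | gamma run: [target] / M | epsilon run: time / min | epsilon run: [target] / M |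
|---|---|---|---|---|---|---|---|
| 0.68 | 0.0180 | 0.68 | 0.0229 | 0.68 | 0.2161 | 0.68 | 0.0104 |
| 2.1 | 0.0443 | 2.1 | 0.0641 | 2.1 | 0.2453 | 2.1 | 0.0299 |
| 4.0 | 0.0717 | 4.0 | 0.1049 | 4.0 | 0.2717 | 4.0 | 0.0485 |
| 6.3 | 0.0906 | 6.3 | 0.1436 | 6.3 | 0.2906 | 6.3 | 0.0626 |
| 9.0 | 0.1064 | 9.0 | 0.1750 | 9.0 | 0.3062 | 9.0 | 0.0745 |
| 12 | 0.1159 | 12 | 0.2004 | 12 | 0.3158 | 12 | 0.0810 |
| 15 | 0.1215 | 15 | 0.2152 | 15 | 0.3205 | 15 | 0.0848 |
| 19 | 0.1237 | 19 | 0.2296 | 19 | 0.3225 | 19 | 0.0868 |

(readings scatter by 0.001 M)

- Overall: starting material + coupling partner -> target, with free catalyst as catalyst.
- Constant volume, constant temperature.
- A reading of a species includes what of it is bound.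
- "The second partner" is coupling partner.
- An order is taken over about fifteen percent of the charge, up and down.

- order of the initial rate in [starting material], near the charge of the eta run, the rate being that where two percent of its starting material are target (one fixed amount of target, the same in the runs compared)
- order of the initial rate in [coupling partner], near the charge of the eta run, the rate being that where two percent of its starting material are target
- target in the beta run at 19 min, as a share of the starting material charged

In the first instants of the eta run, 0.0120 M of free catalyst faces 0.400 M of starting material, the limiting reagent, and 1.00 M of coupling partner. Over the first 0.68 min of the eta run, target forms at 0.0265 M min⁻¹ on average. The theta run, with twice the starting material, has made 1.45 times as much target as the eta run by 2.1 min, which reads as a rough mean order of 0.533. The epsilon run, with half the coupling partner, has made 0.675 of the eta amount by then, a rough mean order of 0.567. The first order, lying below one, suggests that part of the catalyst is already held on starting material.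

By the middle of the eta run, the rate between 9.0 min and 12 min is 0.003167 M min⁻¹, far lower than at the start, though 0.294 M of starting material remained at 9.0 min. Added target shows no brake in these readings: the gamma run, charged with 0.200 M of it, gains 0.1225 M by 19 min, and the eta run gains 0.1237 M.

The reckoning here therefore supposes that the catalyst dies, and follows one catalyst molecule. Whenever it is free, it may take up starting material or die, and the odds of going on grow in proportion to [S], the concentration of starting material. Turnovers per catalyst lost then scale with [S], so each catalyst lost consumes a constant share of what remains. The natural quantity is the burn B, the natural logarithm of starting material charged over starting material left, which should climb to one ceiling in the eta and theta runs, both charged with 1.00 M of coupling partner.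

At the end of the eta run, at 19 min, the burn is 0.370, and the last interval adds 2.20 mM of target, so this reading is taken as the ceiling. Let B approach its ceiling as one minus an exponential with time constant τ, the catalyst's lifetime. The eta reading at 9.0 min is a burn of 0.309, which gives τ = 4.98 min. The theta reading at 12 min is a burn of 0.288, which gives τ = 7.94 min, so in these readings the theta run, with more starting material, shows a longer life.

For the beta run, τ continued in a straight line to 1.20 M of starting material is 10.9 min. The epsilon burn at 19 min is 0.245, and the eta burn is 1.51 times that. Assuming that the 2.00 M of coupling partner in the beta run multiplies the eta burn by the same factor, and ignoring the coupling partner consumed, the ceiling for the beta run is 0.560. At 19 min, 82.5% of it is reached, so the burn is 0.462, which is 37.0% of the starting material.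

The forecast puts the orders at 0.42, below the 0.533 here, and 0.7, above the 0.567 here, and the share at 35%, below the reckoned share, holding that “starting material saturates and protects the catalyst”.

The beta run gives 36.5% at 19 min, with orders of 0.55 in starting material and 0.60 in coupling partner near the eta charge.

free catalyst + starting material ⇌ catalyst-substrate complex (110.4 M⁻¹ min⁻¹, 35.46 min⁻¹); catalyst-substrate complex + coupling partner → target + free catalyst (13.02 M⁻¹ min⁻¹); free catalyst → spent catalyst (0.3540 min⁻¹); 2 coupling partner ⇌ idle reagent dimer, settled at all times (3.240 M⁻¹) The fit with the main steps alone forecasts 52.0% for the beta run. The simulated share is a burn of 0.455, against the 0.462 reckoned, and 1.23 times the eta burn of 0.370. In the gamma run, counting the target gained since the start, the burn at 19 min is 0.366.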